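**Retrosynthetic overview**

1. The target is the C8 acetate of an 8-hydroxy furofuran; the acetate is put on last by peracetylation followed by selective aminolysis of the aryl acetate.
2. Key disconnection: the C7–O bond of ring A (O–C7–C8–C8'–C9'). The strategy rests on one feature: of the two aryl rings only the one on C7 has a free para-hydroxyl, so only C7 can become the exocyclic terminus of a p-quinone methide, which the C9' hydroxyl then captures.
3. Ring B (O–C7'–C8'–C8–C9) is closed earlier by the same oxidation at C7', at a stage where the C7' aryl is the only free phenol and the C7 aryl is O-benzylated. O-Methylation then makes that ring an inert 3,4-dimethoxyphenyl group, and hydrogenolysis frees the C7 phenol.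
4. The acyclic 2,3-bis(arylmethyl)butane-1,2,4-triol comes from diethyl (S)-malate: Fráter–Seebach alkylation sets C8', Seebach dioxolanone alkylation makes C8 quaternary with retention, and LiAlH4 gives the triol.
5. Ring order: ring B (step 11), then ring A (step 14).

Key step: step 14

Remark: lignan numbering is used (C7, C8, C9 for the guaiacyl half; C7', C8', C9' for the dimethoxyphenyl half); diethyl (S)-malate and [4-(benzyloxy)-3-methoxyphenyl]methanol are taken as purchased, and the minor diastereomers expected in steps 5 and 7 are assumed to be removable by chromatography or crystallisation.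

**Route**

Step 1
Reactants: 1 vanillin
Product: 2 4-(allyloxy)-3-methoxybenzaldehyde
Conditions: allyl bromide, K2CO3, DMF, rt
Reagents that add atoms: allyl bromide, C=CCBr
Why: Williamson etherification of the phenoxide; the allyl ether is chosen because it can later be removed in the presence of a benzyl ether.

Step 2
Reactants: 2 4-(allyloxy)-3-methoxybenzaldehyde
Product: 3 [4-(allyloxy)-3-methoxyphenyl]methanol
Conditions: NaBH4, MeOH, 0 °C
Reagents that add atoms: none
Why: Borohydride reduction of the aryl aldehyde to the benzylic alcohol, to which the allyl ether is inert.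

Step 3
Reactants: 3 [4-(allyloxy)-3-methoxyphenyl]methanol
Product: 4 4-(allyloxy)-3-methoxybenzyl bromide
Conditions: PBr3, Et2O, 0 °C; used crude
Reagents that add atoms: phosphorus tribromide, BrP(Br)Br
Why: Substitution of the electron-rich benzylic alcohol through its phosphite ester should give the bromide cleanly; it is used at once because such bromides are labile.

Step 4
Reactants: 5 [4-(benzyloxy)-3-methoxyphenyl]methanol
Product: 6 4-(benzyloxy)-3-methoxybenzyl bromide
Conditions: PBr3, Et2O, 0 °C
Reagents that add atoms: phosphorus tribromide, BrP(Br)Br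
Why: Same benzylic alcohol-to-bromide substitution as in step 3, here on the O-benzyl series.

Step 5
Reactants: 7 diethyl (S)-malate; 4 4-(allyloxy)-3-methoxybenzyl bromide
Product: 9 diethyl (2S,3R)-3-{[4-(allyloxy)-3-methoxyphenyl]methyl}-2-hydroxybutanedioate, via dilithium alkoxide enolate 8 (not isolated)
Conditions: LiN(iPr)2 (2.2 equiv), THF, −78 to −20 °C; then 4, −78 to −10 °C; aq. HCl
Reagents that add atoms: none
Why: Fráter–Seebach alkylation, in which the chelated alkoxide enolate is attacked at C8' on the face anti to the C8 oxygen, so the existing C8 centre of the malate sets C8' as 3R (the same sense as the known allylation of this dianion).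

Step 6
Reactants: 9 diethyl (2S,3R)-3-{[4-(allyloxy)-3-methoxyphenyl]methyl}-2-hydroxybutanedioate
Product: 10 (2S,3R)-3-{[4-(allyloxy)-3-methoxyphenyl]methyl}-2-hydroxybutanedioic acid
Conditions: KOH, EtOH–H2O, rt; then aq. HCl
Reagents that add atoms: potassium hydroxide, [K+].[OH-]
Why: Saponification of both esters; once the carboxylate has formed, the C8' hydrogen is no longer acidic enough to epimerise.

Step 7
Reactants: 10 (2S,3R)-3-{[4-(allyloxy)-3-methoxyphenyl]methyl}-2-hydroxybutanedioic acid; 11 pivalaldehyde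
Product: 12 (2R)-3-[4-(allyloxy)-3-methoxyphenyl]-2-[(2S,4S)-2-tert-butyl-5-oxo-1,3-dioxolan-4-yl]propanoic acid
Conditions: TsOH (cat.), H2SO4 (cat.), pentane–CH2Cl2, reflux, Dean–Stark
Reagents that add atoms: none
Why: Seebach acetalisation of the α-hydroxy acid half (C8–OH with the C9 carboxyl) gives the five-membered dioxolanone, and the cis acetal is the thermodynamic product, so the C8 configuration is copied into the new acetal centre.

Step 8
Reactants: 12 the cis dioxolanone acid; 6 4-(benzyloxy)-3-methoxybenzyl bromide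
Product: 14 (2R)-3-[4-(allyloxy)-3-methoxyphenyl]-2-[(2S,4S)-4-{[4-(benzyloxy)-3-methoxyphenyl]methyl}-2-tert-butyl-5-oxo-1,3-dioxolan-4-yl]propanoic acid, via dilithium carboxylate enolate 13 (not isolated)
Conditions: 6 (1.1 equiv), THF, −78 °C; LiN(SiMe3)2 (2.2 equiv) added slowly to the mixture; aq. HCl
Reagents that add atoms: none
Why: Seebach self-regeneration of stereocentres, in which the dioxolanone enolate is benzylated anti to the tert-butyl group, so the arylmethyl group takes the place of the C8 hydrogen with retention and C8 becomes quaternary (base is added to the substrate and bromide together so that the labile enolate is trapped as it forms).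

Step 9
Reactants: 14 the C8-benzylated dioxolanone acid
Product: 15 (2S,3S)-3-{[4-(allyloxy)-3-methoxyphenyl]methyl}-2-{[4-(benzyloxy)-3-methoxyphenyl]methyl}butane-1,2,4-triol
Conditions: LiAlH4 (excess), THF, 0 °C to reflux; aqueous work-up
Reagents that add atoms: none
Why: Hydride reduction of the C9' carboxylic acid and of the dioxolanone carbonyl (C9) to primary alcohols, with collapse of the acetal to release the tertiary C8 hydroxyl; no stereocentre is touched and both aryl ethers survive.

Step 10
Reactants: 15 the allyl benzyl triol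
Product: 16 (2S,3S)-2-{[4-(benzyloxy)-3-methoxyphenyl]methyl}-3-[(4-hydroxy-3-methoxyphenyl)methyl]butane-1,2,4-triol
Conditions: Pd(PPh3)4 (5 mol %), morpholine, THF, rt
Reagents that add atoms: none
Why: Tsuji–Trost deallylation, in which zerovalent palladium ionises the aryl allyl ether and morpholine captures the allyl group, leaving the benzyl ether and the alcohols alone.

Step 11
Reactants: 16 the monophenol triol
Product: 18 (3S,4R,5S)-3-{[4-(benzyloxy)-3-methoxyphenyl]methyl}-5-(4-hydroxy-3-methoxyphenyl)-4-(hydroxymethyl)oxolan-3-ol, via p-quinone methide 17 (not isolated)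
Conditions: Ag2O (1.5 equiv), CH2Cl2–acetone, rt, dark
Reagents that add atoms: none
Why: Ag2O oxidation of the only free 4-alkyl-2-methoxyphenol gives the p-quinone methide at C7', and the C9 hydroxyl adds 5-exo-trig (oxa-conjugate addition) to close ring B; the aryl group should settle trans to the C8' hydroxymethyl group, which is the less crowded and thermodynamically preferred 2,3-trans oxolane, so C7' is set as S.

Step 12
Reactants: 18 the ring B phenol
Product: 19 (3S,4R,5S)-3-{[4-(benzyloxy)-3-methoxyphenyl]methyl}-5-(3,4-dimethoxyphenyl)-4-(hydroxymethyl)oxolan-3-ol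
Conditions: MeI, K2CO3, acetone, reflux
Reagents that add atoms: iodomethane, CI
Why: Williamson O-methylation; carbonate deprotonates only the phenol, so the primary and tertiary alcohols are not alkylated.

Step 13
Reactants: 19 the O-benzyl oxolane
Product: 20 (3S,4R,5S)-5-(3,4-dimethoxyphenyl)-3-[(4-hydroxy-3-methoxyphenyl)methyl]-4-(hydroxymethyl)oxolan-3-ol
Conditions: H2 (1 atm), Pd/C (10%), EtOAc, rt, stopped at full conversion
Reagents that add atoms: none
Why: Hydrogenolysis of the aryl benzyl ether, which is much faster in neutral ethyl acetate than cleavage of the cyclic benzylic C7'–O bond.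

Step 14
Reactants: 20 the ring B oxolane with free C7 phenol
Product: 22 (1S,2R,5R,6S)-6-(3,4-dimethoxyphenyl)-2-(4-hydroxy-3-methoxyphenyl)-3,7-dioxabicyclo[3.3.0]octan-1-ol, via p-quinone methide 21 (not isolated)
Conditions: Ag2O (1.5 equiv), CH2Cl2, rt, dark
Reagents that add atoms: none
Why: Ag2O removes two electrons and two protons from the single free 4-alkyl-2-methoxyphenol (through the phenoxyl radical) to give p-quinone methide 21, whose exocyclic terminus is C7; the 3,4-dimethoxyphenyl ring has no phenol and cannot react this way. The closest known reaction type is the Ag2O or DDQ oxidation of 4-alkylguaiacols to p-quinone methides with intramolecular capture by an alcohol, as in biomimetic lignan ether formation. Ring A (O–C7–C8–C8'–C9') closes by 5-exo-trig oxa-conjugate addition of the C9' hydroxyl to C7 with rearomatisation, and C7–O is the only bond formed. The new stereocentre C7 is controlled by the ring fusion: the two oxolanes can only be cis-fused, and the flat quinone methide turns away from ring B, so the aryl group ends on the convex face, cis to the C8 hydroxyl (7R in lignan numbering), which is also the more stable epimer. The step needs selectivity for C7 over C7', secured by the single free phenol, and for the C9' hydroxyl over the C8 hydroxyl, which could only give an epoxide; because C8 is quaternary, 21 cannot tautomerise to a styrene.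

Step 15
Reactants: 22 the 8-hydroxy furofuran phenol
Product: 23 (1S,2R,5R,6S)-2-(4-acetoxy-3-methoxyphenyl)-6-(3,4-dimethoxyphenyl)-3,7-dioxabicyclo[3.3.0]octan-1-yl acetate
Conditions: Ac2O (excess), Et3N, DMAP, CH2Cl2, rt to 40 °C
Reagents that add atoms: acetic anhydride, CC(=O)OC(C)=O
Why: DMAP-catalysed acylation (Steglich–Höfle conditions) is strong enough to acetylate the tertiary bridgehead alcohol as well as the phenol, and the basic medium avoids acid-induced epimerisation of the benzylic ethers.

Step 16
Reactants: 23 the diacetate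
Product: 24 (1S,2R,5R,6S)-6-(3,4-dimethoxyphenyl)-2-(4-hydroxy-3-methoxyphenyl)-3,7-dioxabicyclo[3.3.0]octan-1-yl acetate (target)
Conditions: pyrrolidine (3 equiv), CH2Cl2, 0 °C to rt
Reagents that add atoms: none
Why: Chemoselective aminolysis, in which the aryl acetate has a good phenoxide leaving group and is cleaved by the secondary amine while the hindered tertiary alkyl acetate is inert.

**Compound list**

1 | vanillin | COc1cc(C=O)ccc1O | starting material
2 | 4-(allyloxy)-3-methoxybenzaldehyde | COc1cc(C=O)ccc1OCC=C | intermediate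
3 | [4-(allyloxy)-3-methoxyphenyl]methanol | COc1cc(CO)ccc1OCC=C | intermediate
4 | 4-(allyloxy)-3-methoxybenzyl bromide | COc1cc(CBr)ccc1OCC=C | intermediate
5 | [4-(benzyloxy)-3-methoxyphenyl]methanol | COc1cc(CO)ccc1OCc1ccccc1 | starting material
6 | 4-(benzyloxy)-3-methoxybenzyl bromide | COc1cc(CBr)ccc1OCc1ccccc1 | intermediate
7 | diethyl (S)-malate | CCOC(=O)C[C@H](O)C(=O)OCC | starting material
8 | dilithium alkoxide enolate of 7 (chelated) | [Li+].[Li+].CCOC(=O)[C@@H]([O-])/C=C(\[O-])OCC | intermediate
9 | diethyl (2S,3R)-3-{[4-(allyloxy)-3-methoxyphenyl]methyl}-2-hydroxybutanedioate | CCOC(=O)[C@@H](O)[C@H](C(=O)OCC)Cc1ccc(OCC=C)c(OC)c1 | intermediate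
10 | (2S,3R)-3-{[4-(allyloxy)-3-methoxyphenyl]methyl}-2-hydroxybutanedioic acid | OC(=O)[C@@H](O)[C@H](C(=O)O)Cc1ccc(OCC=C)c(OC)c1 | intermediate
11 | pivalaldehyde | CC(C)(C)C=O | starting material
12 | (2R)-3-[4-(allyloxy)-3-methoxyphenyl]-2-[(2S,4S)-2-tert-butyl-5-oxo-1,3-dioxolan-4-yl]propanoic acid (cis acetal) | CC(C)(C)[C@@H]1OC(=O)[C@H]([C@H](C(=O)O)Cc2ccc(OCC=C)c(OC)c2)O1 | intermediate
13 | dilithium carboxylate enolate of 12 | [Li+].[Li+].CC(C)(C)[C@@H]1OC([O-])=C([C@H](C(=O)[O-])Cc2ccc(OCC=C)c(OC)c2)O1 | intermediate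
14 | (2R)-3-[4-(allyloxy)-3-methoxyphenyl]-2-[(2S,4S)-4-{[4-(benzyloxy)-3-methoxyphenyl]methyl}-2-tert-butyl-5-oxo-1,3-dioxolan-4-yl]propanoic acid | CC(C)(C)[C@@H]1OC(=O)[C@](Cc2ccc(OCc3ccccc3)c(OC)c2)([C@H](C(=O)O)Cc2ccc(OCC=C)c(OC)c2)O1 | intermediate
15 | (2S,3S)-3-{[4-(allyloxy)-3-methoxyphenyl]methyl}-2-{[4-(benzyloxy)-3-methoxyphenyl]methyl}butane-1,2,4-triol | COc1cc(C[C@@](O)(CO)[C@H](CO)Cc2ccc(OCC=C)c(OC)c2)ccc1OCc1ccccc1 | intermediate
16 | (2S,3S)-2-{[4-(benzyloxy)-3-methoxyphenyl]methyl}-3-[(4-hydroxy-3-methoxyphenyl)methyl]butane-1,2,4-triol | COc1cc(C[C@@](O)(CO)[C@H](CO)Cc2ccc(O)c(OC)c2)ccc1OCc1ccccc1 | intermediate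
17 | p-quinone methide from 16, exocyclic C7' alkene (geometry not defined) | COC1=CC(=C[C@@H](CO)[C@](O)(CO)Cc2ccc(OCc3ccccc3)c(OC)c2)C=CC1=O | intermediate
18 | (3S,4R,5S)-3-{[4-(benzyloxy)-3-methoxyphenyl]methyl}-5-(4-hydroxy-3-methoxyphenyl)-4-(hydroxymethyl)oxolan-3-ol | COc1cc(C[C@@]2(O)CO[C@H](c3ccc(O)c(OC)c3)[C@H]2CO)ccc1OCc1ccccc1 | intermediate
19 | (3S,4R,5S)-3-{[4-(benzyloxy)-3-methoxyphenyl]methyl}-5-(3,4-dimethoxyphenyl)-4-(hydroxymethyl)oxolan-3-ol | COc1cc(C[C@@]2(O)CO[C@H](c3ccc(OC)c(OC)c3)[C@H]2CO)ccc1OCc1ccccc1 | intermediate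
20 | (3S,4R,5S)-5-(3,4-dimethoxyphenyl)-3-[(4-hydroxy-3-methoxyphenyl)methyl]-4-(hydroxymethyl)oxolan-3-ol (key-step precursor) | COc1cc(C[C@@]2(O)CO[C@H](c3ccc(OC)c(OC)c3)[C@H]2CO)ccc1O | intermediate
21 | p-quinone methide from 20, exocyclic C7 alkene (geometry not defined) | COC1=CC(=C[C@@]2(O)CO[C@H](c3ccc(OC)c(OC)c3)[C@H]2CO)C=CC1=O | intermediate
22 | (1S,2R,5R,6S)-6-(3,4-dimethoxyphenyl)-2-(4-hydroxy-3-methoxyphenyl)-3,7-dioxabicyclo[3.3.0]octan-1-ol (deacetyl target) | COc1cc([C@H]2OC[C@@H]3[C@@H](c4ccc(OC)c(OC)c4)OC[C@]23O)ccc1O | intermediate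
23 | (1S,2R,5R,6S)-2-(4-acetoxy-3-methoxyphenyl)-6-(3,4-dimethoxyphenyl)-3,7-dioxabicyclo[3.3.0]octan-1-yl acetate | COc1cc([C@H]2OC[C@@H]3[C@@H](c4ccc(OC)c(OC)c4)OC[C@]23OC(C)=O)ccc1OC(C)=O | intermediate
24 | (1S,2R,5R,6S)-6-(3,4-dimethoxyphenyl)-2-(4-hydroxy-3-methoxyphenyl)-3,7-dioxabicyclo[3.3.0]octan-1-yl acetate | COc1cc([C@H]2OC[C@@H]3[C@@H](c4ccc(OC)c(OC)c4)OC[C@]23OC(C)=O)ccc1O | target

**Step count and risks**

Total steps: 16. Longest linear sequence: 15 (vanillin 1 to target 24 through steps 1–3 and 5–16).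

Steps most likely to fail:

1. Step 14 (key step). The product is itself a 4-(α-alkoxyalkyl)-2-methoxyphenol and may be oxidised a second time at C7, opening ring A to an aryl ketone. Phenoxyl radicals may also couple to biaryl dimers before the hindered, neopentylic C7 hydrogen is lost. The fallback sets out from 12 and comes back at 22; it brings C7 in at the alcohol oxidation level so that ring A can be closed by acid instead of by phenol oxidation. The enolate of 12 (LiN(SiMe3)2, THF, −78 °C) is added to purchased 4-(benzyloxy)-3-methoxybenzaldehyde, anti to the tert-butyl group, to give the C7-hydroxy dioxolanone acid F1 (both C7 epimers are usable). LiAlH4 then gives the tetraol F2, and Pd(PPh3)4 with morpholine gives the monophenol tetraol F3. Ag2O closes ring B as in step 11 to give the C7-hydroxy oxolane phenol F4, and MeI with K2CO3 gives the C7-hydroxy dimethoxyphenyl oxolane F5. A catalytic amount of camphorsulfonic acid in CH2Cl2 ionises the 4-benzyloxybenzylic alcohol, and the C9' hydroxyl closes ring A under thermodynamic control to the O-benzyl furofuran F6. Hydrogenolysis (H2, Pd/C, EtOAc) then gives 22.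

2. Step 11. The quinone methide at C7' has a hydrogen on C8' and may tautomerise to a 4-hydroxystyrene, which would erase the C8' stereocentre. Facial selectivity at C7' may also be incomplete, and the product phenol may be oxidised further. The fallback sets out from 6 and comes back at 19; it brings the C7' oxygen in by an aldol addition and closes ring B by acid. Purchased L-malic acid and pivalaldehyde 11 give the cis dioxolanone acid F7 (TsOH, H2SO4, pentane, reflux). LiN(SiMe3)2 and 6 give the C8-benzylated dioxolanone acid F8. LiBH4 reduces only the dioxolanone carbonyl, and acidification closes the 4-hydroxy-4-(arylmethyl)oxolan-2-one F9. Its dilithium alkoxide enolate (LiN(iPr)2, 2.2 equiv, THF, −78 °C) adds to purchased veratraldehyde at C8' to give the aldol lactone F10. Approach anti to the arylmethyl group is expected on steric grounds, as in aldol reactions of 4-benzyl butyrolactones, but this selectivity is the weak point of the fallback and the C8' epimer would have to be separated; the C7' epimers are both usable. LiAlH4 gives the tetraol F11, and catalytic camphorsulfonic acid in CH2Cl2 at 0 °C closes ring B through the C7' benzylic cation under thermodynamic control (aryl trans to the hydroxymethyl group), arriving at 19.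

3. Step 8. The dioxolanone enolate may fragment before it is alkylated, and the C8' stereocentre in the side chain may erode the preference for attack anti to the tert-butyl group. The fallback sets out from 12 and comes back at 15; it lets the ring stereocentre C8' of a lactone control the alkylation instead of the acetal. BH3·SMe2 reduces the free C9' acid of 12, and TsOH closes the new alcohol onto the dioxolanone carbonyl with loss of pivalaldehyde to give the cis 3-hydroxy-4-(arylmethyl)oxolan-2-one F12. Et3SiCl and imidazole give the triethylsilyl ether F13. Its lactone enolate (LiN(iPr)2, THF, −78 °C) is alkylated with 6 anti to the C8' arylmethyl group, the usual trans-selective alkylation of 4-substituted butyrolactones, to give the quaternary silyl ether F14. Aqueous HCl in THF gives the hydroxy lactone F15, and LiAlH4 reduces it to 15.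

**Further compounds**

F1 | step 14 | (2R)-3-[4-(allyloxy)-3-methoxyphenyl]-2-[(2S,4R)-4-{[4-(benzyloxy)-3-methoxyphenyl](hydroxy)methyl}-2-tert-butyl-5-oxo-1,3-dioxolan-4-yl]propanoic acid (C7 epimers) | CC(C)(C)[C@@H]1OC(=O)[C@](C(O)c2ccc(OCc3ccccc3)c(OC)c2)([C@H](C(=O)O)Cc2ccc(OCC=C)c(OC)c2)O1
F2 | step 14 | C7-hydroxy analogue of triol 15 (tetraol, C7 epimers) | COc1cc(C(O)[C@@](O)(CO)[C@H](CO)Cc2ccc(OCC=C)c(OC)c2)ccc1OCc1ccccc1
F3 | step 14 | C7-hydroxy analogue of monophenol 16 | COc1cc(C(O)[C@@](O)(CO)[C@H](CO)Cc2ccc(O)c(OC)c2)ccc1OCc1ccccc1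
F4 | step 14 | C7-hydroxy analogue of oxolane phenol 18 | COc1cc(C(O)[C@@]2(O)CO[C@H](c3ccc(O)c(OC)c3)[C@H]2CO)ccc1OCc1ccccc1
F5 | step 14 | C7-hydroxy analogue of oxolane 19 | COc1cc(C(O)[C@@]2(O)CO[C@H](c3ccc(OC)c(OC)c3)[C@H]2CO)ccc1OCc1ccccc1
F6 | step 14 | O-benzyl ether of furofuran 22 | COc1cc([C@H]2OC[C@@H]3[C@@H](c4ccc(OC)c(OC)c4)OC[C@]23O)ccc1OCc1ccccc1
F7 | step 11 | (2S,4S)-2-tert-butyl-5-oxo-1,3-dioxolane-4-acetic acid | CC(C)(C)[C@@H]1OC(=O)[C@H](CC(=O)O)O1
F8 | step 11 | (2S,4S)-4-{[4-(benzyloxy)-3-methoxyphenyl]methyl}-2-tert-butyl-5-oxo-1,3-dioxolane-4-acetic acid | CC(C)(C)[C@@H]1OC(=O)[C@](Cc2ccc(OCc3ccccc3)c(OC)c2)(CC(=O)O)O1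
F9 | step 11 | (4S)-4-{[4-(benzyloxy)-3-methoxyphenyl]methyl}-4-hydroxyoxolan-2-one | O=C1C[C@@](O)(Cc2ccc(OCc3ccccc3)c(OC)c2)CO1
F10 | step 11 | aldol lactone, 3-[(3,4-dimethoxyphenyl)(hydroxy)methyl] derivative of F9 with the side chain cis to the C8 hydroxyl (C7' epimers) | O=C1[C@H](C(O)c2ccc(OC)c(OC)c2)[C@@](O)(Cc2ccc(OCc3ccccc3)c(OC)c2)CO1
F11 | step 11 | tetraol, C7'-hydroxy open-chain precursor of 19 (C7' epimers) | COc1cc(C[C@@](O)(CO)[C@H](CO)C(O)c2ccc(OC)c(OC)c2)ccc1OCc1ccccc1
F12 | step 8 | (3S,4S)-4-{[4-(allyloxy)-3-methoxyphenyl]methyl}-3-hydroxyoxolan-2-one | O=C1[C@@H](O)[C@@H](Cc2ccc(OCC=C)c(OC)c2)CO1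
F13 | step 8 | triethylsilyl ether of F12 | O=C1[C@@H](O[Si](CC)(CC)CC)[C@@H](Cc2ccc(OCC=C)c(OC)c2)CO1
F14 | step 8 | 3-{[4-(benzyloxy)-3-methoxyphenyl]methyl} derivative of F13 (arylmethyl groups trans) | O=C1[C@](O[Si](CC)(CC)CC)(Cc2ccc(OCc3ccccc3)c(OC)c2)[C@@H](Cc2ccc(OCC=C)c(OC)c2)CO1
F15 | step 8 | hydroxy lactone from F14 | O=C1[C@](O)(Cc2ccc(OCc3ccccc3)c(OC)c2)[C@@H](Cc2ccc(OCC=C)c(OC)c2)CO1
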